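**Retrosynthetic overview**
- C11–OH: reagent-controlled 1,2-reduction of a cyclopropyl E-enone, as the last step.
- C12=C13 and C14–O: HWE union of a cyclopropyl-lactone β-keto phosphonate with (S)-2-aminoxy-(Z)-dec-4-enal made in situ by D-proline catalysis. No protecting groups are used.
- Cyclopropane (ring A) and oxocenone (ring B): both come from one acyclic (7R,8R)-epoxy keto-phosphonate acid in one flask. The C10 carbanion opens the oxirane at C8 (ring A first), and the C7–O it releases is acylated by C1 (ring B second).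
- Oxirane (temporary ring, formed first and consumed in the key step): Shi epoxidation of the 7E-alkene. The 4Z-alkene comes from alkyne semihydrogenation.
- C1–C12 chain: methyl pent-4-ynoate + (E)-1,4-dibromobut-2-ene + dimethyl (2-oxopropyl)phosphonate, joined by two alkylations.

Assumption: a sequence run in one flask without work-up counts as one step; atom labels C1–C22 follow the chain of the target (C1 = lactone carbonyl, C9 = cyclopropane CH2).

**Step 1**
Reactants: 1 methyl pent-4-ynoate; 2 (E)-1,4-dibromobut-2-ene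
Product: 3 methyl (7E)-9-bromonon-7-en-4-ynoate
Conditions: 2 (3 equiv), CuBr (10 mol%), n-Bu4NBr (10 mol%), K2CO3 (1.5 equiv), DMF, 0 °C → rt
Reagents that add atoms: none
Why: Copper-catalysed SN2 allylation of a terminal alkyne through its monovalent copper acetylide (1,4-enyne synthesis); the excess of the symmetrical dibromide holds the reaction at mono-substitution, the E geometry of 2 is carried over, and no stereocenter is formed.

**Step 2**
Reactants: 3 methyl (7E)-9-bromonon-7-en-4-ynoate; 4 dimethyl (2-oxopropyl)phosphonate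
Product: 7 (7E)-12-(dimethoxyphosphoryl)-11-oxododec-7-en-4-ynoic acid, via phosphonate dianion 5 (not isolated), via methyl ester 6 (not isolated)
Conditions: 4 (1.3 equiv), NaH, THF, 0 °C; n-BuLi, 0 °C; 3, −78 → −20 °C; then LiOH, H2O, rt; 1 M HCl to pH 3
Reagents that add atoms: lithium hydroxide [Li+].[OH-]
Why: γ-Alkylation of a β-keto phosphonate dianion, which reacts only at its more basic terminal carbon (future C10) and displaces the primary allylic bromide (SN2) at −78 °C much faster than it attacks the ester, followed by ordinary saponification in the same flask; no stereocenter is formed.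

**Step 3**
Reactants: 7 (7E)-12-(dimethoxyphosphoryl)-11-oxododec-7-en-4-ynoic acid
Product: 8 6-[(2R,3R)-3-[4-(dimethoxyphosphoryl)-3-oxobutyl]oxiran-2-yl]hex-4-ynoic acid
Conditions: D-fructose-derived Shi ketone (0.5 equiv in portions), KHSO5 (as 2KHSO5·KHSO4·K2SO4, 1.5 equiv), NaHCO3, n-Bu4NHSO4 (cat.), MeCN/aq. Na2EDTA, pH 7.5–8, 0 °C; NaH2PO4 to pH 4
Reagents that add atoms: potassium peroxymonosulfate [K+].[O-]S(=O)(=O)OO
Why: Shi asymmetric epoxidation, in which the chiral dioxirane attacks the only alkene through the spiro transition state and, for E-1,2-dialkyl alkenes with the D-fructose-derived ketone, gives the (R,R)-epoxide (sets C7 and C8); the alkyne is inert to dioxiranes and at pH 8 the keto phosphonate stays un-enolised.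

**Step 4**
Reactants: 8 6-[(2R,3R)-3-[4-(dimethoxyphosphoryl)-3-oxobutyl]oxiran-2-yl]hex-4-ynoic acid
Product: 9 (4Z)-6-[(2R,3R)-3-[4-(dimethoxyphosphoryl)-3-oxobutyl]oxiran-2-yl]hex-4-enoic acid
Conditions: H2 (1 atm), 5% Pd/CaCO3 poisoned with Pb(OAc)2, quinoline, EtOAc, rt
Reagents that add atoms: none
Why: Lindlar-type syn semihydrogenation gives the 4Z-alkene, and the non-allylic epoxide, the ketone and the phosphonate are untouched; no stereocenter is formed.

**Step 5 (key step)**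
Reactants: 9 (4Z)-6-[(2R,3R)-3-[4-(dimethoxyphosphoryl)-3-oxobutyl]oxiran-2-yl]hex-4-enoic acid
Product: 13 dimethyl [2-oxo-2-[(1R,2R)-2-[(2R,4Z)-8-oxo-3,6,7,8-tetrahydro-2H-oxocin-2-yl]cyclopropyl]ethyl]phosphonate, via trianion 10 (not isolated), via hydroxy acid 11 (not isolated), via mixed anhydride 12 (not isolated)
Conditions: NaH (2.1 equiv), THF/DMPU, 0 °C; n-BuLi (1.05 equiv), −78 → 0 °C; Et3N·HCl (3.1 equiv), rt; 2,4,6-Cl3C6H2COCl (1.1 equiv), rt; then syringe pump into DMAP (6 equiv), toluene, 80 °C (final 1 mM)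
Reagents that add atoms: none
Why: Proposed new method: NaH removes the CO2H and C12–H protons and n-BuLi then the C10–H proton, as in classical β-keto phosphonate dianion chemistry, so C10 is the only strongly nucleophilic site and opens the oxirane at C8 by a collinear 3-exo-tet SN2 attack (inversion at C8, retention at C7, trans ring on steric grounds so C10 = R; attack at C7 would need a cyclobutane, and C12 or O attack by the stabilised half of the dianion is far slower), driven by exchange of a carbanion for an alkoxide; protonation in the flask then gives seco acid 11, whose freshly unmasked C7–OH is acylated by C1 under Yamaguchi mixed-anhydride/DMAP high dilution with the Z-alkene pre-organising the eight-membered ring; the closest known reaction types are γ-alkylation of β-keto phosphonate dianions by epoxides, base-induced closure of γ,δ-epoxy ketones, esters and nitriles to trans-cyclopropyl carbinols, the glycidyl derivative/malonate cyclopropanation–lactonisation, and Yamaguchi closure of (Z)-oxocenones.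

**Step 6**
Reactants: 13 dimethyl [2-oxo-2-[(1R,2R)-2-[(2R,4Z)-8-oxo-3,6,7,8-tetrahydro-2H-oxocin-2-yl]cyclopropyl]ethyl]phosphonate; 14 (Z)-dec-4-enal
Product: 17 (5Z,8R)-8-[(1R,2R)-2-[(2E,4S,6Z)-4-hydroxydodeca-2,6-dienoyl]cyclopropyl]-3,4,7,8-tetrahydro-2H-oxocin-2-one, via aminoxy aldehyde 15 (not isolated), via anilinooxy enone 16 (not isolated)
Conditions: 14 (1.6 equiv), PhNO (1.5 equiv), D-proline (30 mol%), MeCN, −20 °C; then 13 (1.0 equiv), LiCl, DBU, 0 °C; then MeOH, Cu(OAc)2·H2O (30 mol%), rt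
Reagents that add atoms: nitrosobenzene O=Nc1ccccc1
Why: Proline-catalysed α-aminoxylation (the enamine attacks the oxygen of PhNO in the hydrogen-bonded Houk–List transition state, and D-proline gives the 2S aldehyde, which becomes C14), then E-selective Masamune–Roush HWE olefination mild enough to spare the aldehyde stereocenter and the lactone, then copper-catalysed N–O cleavage.

**Step 7**
Reactants: 17 (5Z,8R)-8-[(1R,2R)-2-[(2E,4S,6Z)-4-hydroxydodeca-2,6-dienoyl]cyclopropyl]-3,4,7,8-tetrahydro-2H-oxocin-2-one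
Product: 18 (5Z,8R)-8-[(1R,2R)-2-[(1R,2E,4S,6Z)-1,4-dihydroxydodeca-2,6-dienyl]cyclopropyl]-3,4,7,8-tetrahydro-2H-oxocin-2-one
Conditions: 2-methyl-CBS-oxazaborolidine (0.5 equiv, enantiomer giving the drawn C11 configuration), catecholborane (3 equiv), toluene, −78 °C; MeOH, then aq. NaHCO3
Reagents that add atoms: none
Why: Corey–Bakshi–Shibata reduction, in which the E-alkenyl arm (made bulkier by the O-borylated C14) acts as the large group and the cyclopropyl as the small group, so the catalyst enantiomer chosen sets the sense of reduction, here 11R (cyclopropyl outranks alkenyl in CIP); catecholborane at −78 °C leaves the lactone and the alkenes alone.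

**Compound list**
1 | methyl pent-4-ynoate | C#CCCC(=O)OC | starting material
2 | (E)-1,4-dibromobut-2-ene | BrC/C=C/CBr | starting material
3 | methyl (7E)-9-bromonon-7-en-4-ynoate | COC(=O)CCC#CC/C=C/CBr | intermediate
4 | dimethyl (2-oxopropyl)phosphonate | CC(=O)CP(=O)(OC)OC | starting material
5 | sodium lithium C1,C3-dianion of 4 | [Na+].[Li+].[CH2-]C(=O)[CH-]P(=O)(OC)OC | intermediate
6 | methyl (7E)-12-(dimethoxyphosphoryl)-11-oxododec-7-en-4-ynoate | COC(=O)CCC#CC/C=C/CCC(=O)CP(=O)(OC)OC | intermediate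
7 | (7E)-12-(dimethoxyphosphoryl)-11-oxododec-7-en-4-ynoic acid | OC(=O)CCC#CC/C=C/CCC(=O)CP(=O)(OC)OC | intermediate
8 | 6-[(2R,3R)-3-[4-(dimethoxyphosphoryl)-3-oxobutyl]oxiran-2-yl]hex-4-ynoic acid | OC(=O)CCC#CC[C@H]1O[C@@H]1CCC(=O)CP(=O)(OC)OC | intermediate
9 | (4Z)-6-[(2R,3R)-3-[4-(dimethoxyphosphoryl)-3-oxobutyl]oxiran-2-yl]hex-4-enoic acid | OC(=O)CC/C=C\C[C@H]1O[C@@H]1CCC(=O)CP(=O)(OC)OC | intermediate
10 | disodium lithium trianion of 9 (carboxylate plus C10,C12-dianion) | [Na+].[Na+].[Li+].[O-]C(=O)CC/C=C\C[C@H]1O[C@@H]1C[CH-]C(=O)[CH-]P(=O)(OC)OC | intermediate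
11 | (4Z,7R)-7-[(1R,2R)-2-[2-(dimethoxyphosphoryl)acetyl]cyclopropyl]-7-hydroxyhept-4-enoic acid | COP(=O)(OC)CC(=O)[C@@H]1C[C@H]1[C@H](O)C/C=C\CCC(=O)O | intermediate
12 | mixed anhydride of 11 and 2,4,6-trichlorobenzoic acid | COP(=O)(OC)CC(=O)[C@@H]1C[C@H]1[C@H](O)C/C=C\CCC(=O)OC(=O)c1c(Cl)cc(Cl)cc1Cl | intermediate
13 | dimethyl [2-oxo-2-[(1R,2R)-2-[(2R,4Z)-8-oxo-3,6,7,8-tetrahydro-2H-oxocin-2-yl]cyclopropyl]ethyl]phosphonate | COP(=O)(OC)CC(=O)[C@@H]1C[C@H]1[C@H]1C/C=C\CCC(=O)O1 | intermediate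
14 | (Z)-dec-4-enal | CCCCC/C=C\CCC=O | starting material
15 | (2S,4Z)-2-[(phenylamino)oxy]dec-4-enal | CCCCC/C=C\C[C@H](ONc1ccccc1)C=O | intermediate
16 | (5Z,8R)-8-[(1R,2R)-2-[(2E,4S,6Z)-4-[(phenylamino)oxy]dodeca-2,6-dienoyl]cyclopropyl]-3,4,7,8-tetrahydro-2H-oxocin-2-one | CCCCC/C=C\C[C@H](ONc1ccccc1)/C=C/C(=O)[C@@H]1C[C@H]1[C@H]1C/C=C\CCC(=O)O1 | intermediate
17 | (5Z,8R)-8-[(1R,2R)-2-[(2E,4S,6Z)-4-hydroxydodeca-2,6-dienoyl]cyclopropyl]-3,4,7,8-tetrahydro-2H-oxocin-2-one | CCCCC/C=C\C[C@H](O)/C=C/C(=O)[C@@H]1C[C@H]1[C@H]1C/C=C\CCC(=O)O1 | intermediate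
18 | (5Z,8R)-8-[(1R,2R)-2-[(1R,2E,4S,6Z)-1,4-dihydroxydodeca-2,6-dienyl]cyclopropyl]-3,4,7,8-tetrahydro-2H-oxocin-2-one (7R,8R,10R,11R,14S) | CCCCC/C=C\C[C@H](O)/C=C/[C@@H](O)[C@@H]1C[C@H]1[C@H]1C/C=C\CCC(=O)O1 | target

**Totals**
Total step count: 7. Longest linear sequence: 7 steps (1 or 2 → 18).

**Three steps most likely to fail**

Step 5. Two things can fail here: forming the trianion in a polyfunctional substrate, and lactonising in the same flask. The fallback runs from 9 back to 17. It puts the olefination ahead of ring formation, so that the ring-closing carbanion is an ordinary cross-conjugated enone enolate that LiHMDS can generate. Acid 9 is condensed with aminoxy aldehyde 15 under the step 6 conditions, with one more equivalent of DBU for the acid, to give the anilinooxy enone acid F1. Cu(OAc)2 in MeOH then frees the hydroxy enone acid F2. TBSCl/imidazole gives the silyl ether acid F3, the acid being recovered free after aqueous work-up. LiHMDS (2.1 equiv, THF, −78 → 0 °C) forms the carboxylate/C10 enolate, which closes the cyclopropane to the cyclopropyl hydroxy acid F4. This is isolated and lactonised separately through the mixed anhydride F5 (2,4,6-trichlorobenzoyl chloride, Et3N, then DMAP, toluene, high dilution) to the silylated enone lactone F6. HF·pyridine returns to 17.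

Step 3. The risks are oxidation of the acidic P–CH2–C=O methylene and only moderate ee. The fallback runs from 1 back to 9. It uses a hydroxyl-directed epoxidation carried out before any phosphonate is present. Ester 1 is coupled (CuI, NaI, K2CO3, DMF) with purchased (E)-4-chlorobut-2-en-1-ol to the enynol ester F7. Semihydrogenation over Pd/CaCO3 poisoned with Pb(OAc)2 gives the (4Z,7E)-dienol ester F8. Sharpless epoxidation (Ti(OiPr)4, D-(−)-diisopropyl tartrate, t-BuOOH, 4 Å sieves, CH2Cl2, −20 °C) touches only the allylic alcohol alkene and gives the (2R,3R)-epoxy alcohol F9. Tf2O/2,6-lutidine at −78 °C gives the epoxy triflate F10. Dianion 5 displaces the triflate at −78 °C to give the epoxy keto-phosphonate methyl ester F11, and LiOH returns to 9.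

Step 7. The catalyst may discriminate poorly between cyclopropyl and alkenyl. The fallback runs from 17 to 18. It replaces asymmetric reduction by an unselective reduction followed by kinetic resolution. NaBH4/CeCl3·7H2O in MeOH at −78 °C gives 18 together with its 11S epimer solandelactone E F12. In 18 both carbinols flanking the C12=C13 alkene have the sense that reacts slowly with the D-(−)-tartrate titanium catalyst, whereas in F12 the C11 carbinol has the fast-reacting sense. Ti(OiPr)4, D-(−)-diisopropyl tartrate and t-BuOOH (0.6 equiv, CH2Cl2, −20 °C) therefore convert only the epimer, into the polar epoxy diol F13. Target 18 is then recovered by chromatography.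

**Further compounds**
F1 | step 5 | (4Z)-6-[(2R,3R)-3-[(4E,6S,8Z)-3-oxo-6-[(phenylamino)oxy]tetradeca-4,8-dienyl]oxiran-2-yl]hex-4-enoic acid | CCCCC/C=C\C[C@H](ONc1ccccc1)/C=C/C(=O)CC[C@H]1O[C@@H]1C/C=C\CCC(=O)O
F2 | step 5 | (4Z)-6-[(2R,3R)-3-[(4E,6S,8Z)-6-hydroxy-3-oxotetradeca-4,8-dienyl]oxiran-2-yl]hex-4-enoic acid | CCCCC/C=C\C[C@H](O)/C=C/C(=O)CC[C@H]1O[C@@H]1C/C=C\CCC(=O)O
F3 | step 5 | (4Z)-6-[(2R,3R)-3-[(4E,6S,8Z)-6-[(tert-butyldimethylsilyl)oxy]-3-oxotetradeca-4,8-dienyl]oxiran-2-yl]hex-4-enoic acid | CCCCC/C=C\C[C@H](O[Si](C)(C)C(C)(C)C)/C=C/C(=O)CC[C@H]1O[C@@H]1C/C=C\CCC(=O)O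
F4 | step 5 | (4Z,7R)-7-[(1R,2R)-2-[(2E,4S,6Z)-4-[(tert-butyldimethylsilyl)oxy]dodeca-2,6-dienoyl]cyclopropyl]-7-hydroxyhept-4-enoic acid | CCCCC/C=C\C[C@H](O[Si](C)(C)C(C)(C)C)/C=C/C(=O)[C@@H]1C[C@H]1[C@H](O)C/C=C\CCC(=O)O
F5 | step 5 | mixed anhydride of F4 and 2,4,6-trichlorobenzoic acid | CCCCC/C=C\C[C@H](O[Si](C)(C)C(C)(C)C)/C=C/C(=O)[C@@H]1C[C@H]1[C@H](O)C/C=C\CCC(=O)OC(=O)c1c(Cl)cc(Cl)cc1Cl
F6 | step 5 | (5Z,8R)-8-[(1R,2R)-2-[(2E,4S,6Z)-4-[(tert-butyldimethylsilyl)oxy]dodeca-2,6-dienoyl]cyclopropyl]-3,4,7,8-tetrahydro-2H-oxocin-2-one | CCCCC/C=C\C[C@H](O[Si](C)(C)C(C)(C)C)/C=C/C(=O)[C@@H]1C[C@H]1[C@H]1C/C=C\CCC(=O)O1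
F7 | step 3 | methyl (7E)-9-hydroxynon-7-en-4-ynoate | COC(=O)CCC#CC/C=C/CO
F8 | step 3 | methyl (4Z,7E)-9-hydroxynona-4,7-dienoate | COC(=O)CC/C=C\C/C=C/CO
F9 | step 3 | methyl (4Z)-6-[(2R,3R)-3-(hydroxymethyl)oxiran-2-yl]hex-4-enoate | COC(=O)CC/C=C\C[C@H]1O[C@@H]1CO
F10 | step 3 | methyl (4Z)-6-[(2R,3R)-3-[[(trifluoromethyl)sulfonyl]oxymethyl]oxiran-2-yl]hex-4-enoate | COC(=O)CC/C=C\C[C@H]1O[C@@H]1COS(=O)(=O)C(F)(F)F
F11 | step 3 | methyl (4Z)-6-[(2R,3R)-3-[4-(dimethoxyphosphoryl)-3-oxobutyl]oxiran-2-yl]hex-4-enoate | COC(=O)CC/C=C\C[C@H]1O[C@@H]1CCC(=O)CP(=O)(OC)OC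
F12 | step 7 | solandelactone E, the 11S epimer of 18 | CCCCC/C=C\C[C@H](O)/C=C/[C@H](O)[C@@H]1C[C@H]1[C@H]1C/C=C\CCC(=O)O1
F13 | step 7 | (5Z,8R)-8-[(1R,2R)-2-[(R)-hydroxy[(2R,3R)-3-[(1S,3Z)-1-hydroxynon-3-enyl]oxiran-2-yl]methyl]cyclopropyl]-3,4,7,8-tetrahydro-2H-oxocin-2-one | CCCCC/C=C\C[C@H](O)[C@H]1O[C@@H]1[C@H](O)[C@@H]2C[C@H]2[C@H]2C/C=C\CCC(=O)O2
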